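**Retrosynthetic overview**

- Ring A of target 12 carries three contiguous substituents: a methoxy oxygen on C2, the acyl carbon (C1 of the nonanone chain) on C1, and a second methoxy oxygen on C6. The route rests on this O/C(=O)/O triad, because the acyl carbon and one flanking oxygen can be placed on two neighbouring ring carbons in one operation.
- Key disconnection: after removing the O-methyl and O-benzyl groups (12 ⇒ 11 ⇒ 10), the aryl–C(=O) bond and the adjacent aryl–O bond of hydroxy ketone 10 are cut together. This gives 3-methoxybenzyne 8 (from silyl triflate 7) and arylnonanoic acid 6.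
- Acid 6 ⇒ ester 5 ⇒ B-alkyl Suzuki coupling of the 9-BBN adduct 4 of methyl non-8-enoate 2 with aryl bromide 3; 2 ⇒ non-8-enoic acid 1.
- Ring order: no ring is formed. Ring A is bought as aryne precursor 7 and ring B as bromide 3.

Key step: step 4

Assumption: the target has no stereocentre, so no stereochemical control is needed; the benzyl ether is kept as phenol protection because it tolerates fluoride at 125 °C and would otherwise be O-arylated by the aryne.

**Route**

Step 1
Reactants: 1 non-8-enoic acid
Product: 2 methyl non-8-enoate
Conditions: MeOH, H2SO4 (cat.), reflux
Reagents that add atoms: methanol, CO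
Why: Fischer esterification, driven by the large excess of methanol, masks the acidic proton that would otherwise destroy 9-BBN, and the isolated terminal alkene is inert to catalytic acid in methanol.

Step 2
Reactants: 2 methyl non-8-enoate; 3 1-(benzyloxy)-4-bromobenzene
Product: 5 methyl 9-[4-(benzyloxy)phenyl]nonanoate, via B-alkyl-9-BBN adduct 4 (not isolated)
Conditions: 9-BBN, THF, 0 °C to rt; then 3, PdCl2(dppf) (3 mol%), aq. K3PO4, THF/DMF, 60 °C
Reagents that add atoms: none
Why: anti-Markovnikov hydroboration with 9-BBN places boron on the terminal carbon without touching the ester, and the B-alkyl Suzuki–Miyaura coupling then joins that primary carbon to the aryl bromide, the wide-bite-angle dppf ligand favouring reductive elimination over beta-hydride elimination.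

Step 3
Reactants: 5 methyl 9-[4-(benzyloxy)phenyl]nonanoate
Product: 6 9-[4-(benzyloxy)phenyl]nonanoic acid
Conditions: LiOH·H2O, THF/MeOH/H2O, rt; then 1 M HCl
Reagents that add atoms: lithium hydroxide, [Li+].[OH-]
Why: saponification of an unhindered methyl ester by acyl substitution with hydroxide, to which the benzyl ether and the alkyl chain are inert.

Step 4
Reactants: 6 9-[4-(benzyloxy)phenyl]nonanoic acid; 7 3-methoxy-2-(trimethylsilyl)phenyl trifluoromethanesulfonate
Product: 10 9-[4-(benzyloxy)phenyl]-1-(2-hydroxy-6-methoxyphenyl)nonan-1-one, via 3-methoxybenzyne 8 (not isolated), via ortho-cesiated aryl ester 9 (not isolated)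
Conditions: CsF (4 equiv), 7 (1.5 equiv), THF, 125 °C, sealed tube
Reagents that add atoms: none
Why: CsF removes the trimethylsilyl group of 7 and triflate departs to give 3-methoxybenzyne 8; the cesium carboxylate of 6 then adds through oxygen to the aryne carbon meta to the methoxy group, so that the carbanion of 9 sits on the carbon ortho to methoxy. That carbanion attacks the neighbouring ester carbonyl through a four-membered transition structure and the ester C–O bond breaks, an anionic ortho-Fries-type 1,3 O-to-C acyl shift that leaves the ketone phenoxide, which gives 10 on work-up. The closest known reaction type is the insertion of arynes into the C–O bond of carboxylic acids to give ortho-hydroxyaryl ketones. No ring is closed and no stereocentre is formed; two skeletal bonds, aryl–C(=O) and aryl–O, are made on adjacent carbons of ring A, with the acyl carbon landing between the methoxy group and the new oxygen. The step needs O-addition at the aryne carbon remote from methoxy, which the distortion of the aryne by the inductively withdrawing methoxy group and the stabilisation of negative charge beside it should secure, and it needs the acyl shift to outrun protonation of 9, which the aprotic medium, the acid held as its cesium salt and the high temperature should favour. The low solubility of CsF in THF keeps the aryne concentration low, which should limit a second arylation of the hindered, chelated product phenoxide.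

Step 5
Reactants: 10 9-[4-(benzyloxy)phenyl]-1-(2-hydroxy-6-methoxyphenyl)nonan-1-one
Product: 11 9-[4-(benzyloxy)phenyl]-1-(2,6-dimethoxyphenyl)nonan-1-one
Conditions: MeI, K2CO3, DMF, 40 °C
Reagents that add atoms: iodomethane, CI
Why: Williamson O-methylation of the phenoxide, with the dipolar aprotic solvent breaking the hydrogen bond to the carbonyl, while carbonate is too weak a base to enolise the hindered ketone.

Step 6
Reactants: 11 9-[4-(benzyloxy)phenyl]-1-(2,6-dimethoxyphenyl)nonan-1-one
Product: 12 1-(2,6-dimethoxyphenyl)-9-(4-hydroxyphenyl)nonan-1-one
Conditions: H2 (1 atm), 10% Pd on carbon, EtOAc, rt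
Reagents that add atoms: none
Why: catalytic hydrogenolysis of the benzylic C–O bond frees the phenol, and the carbonyl, twisted out of conjugation by the two ortho methoxy groups, should resist reduction under these mild conditions.

**Compound list**

1 | non-8-enoic acid | OC(=O)CCCCCCC=C | starting material
2 | methyl non-8-enoate | COC(=O)CCCCCCC=C | intermediate
3 | 1-(benzyloxy)-4-bromobenzene | Brc1ccc(OCc2ccccc2)cc1 | starting material
4 | methyl 9-(9-borabicyclo[3.3.1]nonan-9-yl)nonanoate (B-alkyl-9-BBN adduct, not isolated) | COC(=O)CCCCCCCCB1C2CCCC1CCC2 | intermediate
5 | methyl 9-[4-(benzyloxy)phenyl]nonanoate | COC(=O)CCCCCCCCc1ccc(OCc2ccccc2)cc1 | intermediate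
6 | 9-[4-(benzyloxy)phenyl]nonanoic acid | OC(=O)CCCCCCCCc1ccc(OCc2ccccc2)cc1 | intermediate
7 | 3-methoxy-2-(trimethylsilyl)phenyl trifluoromethanesulfonate | COc1cccc(OS(=O)(=O)C(F)(F)F)c1[Si](C)(C)C | starting material
8 | 3-methoxybenzyne (1,2-didehydro-3-methoxybenzene, not isolated) | COC1=CC=CC#C1 | intermediate
9 | [2-({9-[4-(benzyloxy)phenyl]nonanoyl}oxy)-6-methoxyphenyl]cesium (ortho-cesiated aryl ester, not isolated) | COc1cccc(OC(=O)CCCCCCCCc2ccc(OCc3ccccc3)cc2)c1[Cs] | intermediate
10 | 9-[4-(benzyloxy)phenyl]-1-(2-hydroxy-6-methoxyphenyl)nonan-1-one | COc1cccc(O)c1C(=O)CCCCCCCCc1ccc(OCc2ccccc2)cc1 | intermediate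
11 | 9-[4-(benzyloxy)phenyl]-1-(2,6-dimethoxyphenyl)nonan-1-one | COc1cccc(OC)c1C(=O)CCCCCCCCc1ccc(OCc2ccccc2)cc1 | intermediate
12 | 1-(2,6-dimethoxyphenyl)-9-(4-hydroxyphenyl)nonan-1-one (CNP0078073.0) | COc1cccc(OC)c1C(=O)CCCCCCCCc1ccc(O)cc1 | target

**Step count**

Total steps: 6. Longest linear sequence: 6 steps (1 to 12); aryne precursor 7 and bromide 3 are bought.

**Steps most likely to fail, with fallbacks**

1. Step 4. The aryl carbanion of 9 may be protonated before the acyl shift, which stops the sequence at the O-aryl ester. The product phenoxide may also be arylated by a second aryne, and the carboxylate may add with imperfect regioselectivity. The fallback sets out from ester 5 and comes back to the route at 11, bypassing steps 3 to 5. Ester 5 is treated with N,O-dimethylhydroxylamine hydrochloride and i-PrMgCl (THF, −20 to 0 °C) to give the Weinreb amide 9-[4-(benzyloxy)phenyl]-N-methoxy-N-methylnonanamide F1. Commercial 1,3-dimethoxybenzene (COc1cccc(OC)c1) is lithiated between its two methoxy groups by directed ortho-metalation (n-BuLi, THF, 0 °C to rt) to give (2,6-dimethoxyphenyl)lithium F2. F2 adds once to F1 (THF, −78 to 0 °C), the chelated tetrahedral adduct holding until the aqueous NH4Cl quench, and this should give dimethoxy ketone 11 directly.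

2. Step 2. Oxidative addition of the electron-rich aryl bromide to zerovalent palladium may be slow, so that protodeboronation of 4 or beta-hydride elimination from the alkylpalladium species diverts material; the ester may also hydrolyse early under the aqueous base. The fallback sets out from 2 and comes back at 5. Cross-metathesis of 2 with commercial 1-(benzyloxy)-4-ethenylbenzene (C=Cc1ccc(OCc2ccccc2)cc1) using the second-generation Grubbs catalyst (CH2Cl2, 40 °C) should give methyl (8E)-9-[4-(benzyloxy)phenyl]non-8-enoate F3. The alkene geometry is irrelevant, because homogeneous hydrogenation with H2 and RhCl(PPh3)3 (toluene/EtOH, rt), which leaves benzyl ethers intact, saturates it to 5.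

3. Step 6. Reduction of the aryl ketone to the carbinol or methylene compound may compete with cleavage of the benzyl ether, or the catalyst may stall and leave the ether in place. The fallback sets out from 11 and comes back at 12 without any hydrogenation. BCl3 with pentamethylbenzene as benzyl-cation scavenger (CH2Cl2, −78 °C) cleaves the aryl benzyl ether by Lewis-acid-mediated benzyl transfer. The low temperature should keep the chelation-assisted loss of the methyl ethers ortho to the carbonyl from setting in. This fallback makes no new compound (F0).

**Further compounds**

F1 | step 4 | 9-[4-(benzyloxy)phenyl]-N-methoxy-N-methylnonanamide | CON(C)C(=O)CCCCCCCCc1ccc(OCc2ccccc2)cc1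
F2 | step 4 | (2,6-dimethoxyphenyl)lithium | [Li]c1c(OC)cccc1OC
F3 | step 2 | methyl (8E)-9-[4-(benzyloxy)phenyl]non-8-enoate | COC(=O)CCCCCC/C=C/c1ccc(OCc2ccccc2)cc1
F0 | step 6 | none | none
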